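**Retrosynthetic overview**
1. The C8–O ester bond is cut to give the bicyclic 8,11-diol and O-acetyl-p-coumaric acid. The diol comes from a C4-methylidene, C6=C7 enone (C8=O) by three face-selective hydrogen deliveries (H7, H8, H4). C15 comes from a C4 ketone, and the C8 ketone from an aryl methyl ether.
2. Key disconnection C5–C1/C5–C6: the bicyclic ketone comes from a monocyclic, achiral aryl diazoketone by an asymmetric intramolecular Büchner reaction (dearomatising cyclopropanation, then strain-releasing norcaradiene opening).
3. Enabling feature: six of the seven atoms of ring B (C1, C10, C9, C8, C7, C6) carry chain, CH3, H, O, C3 unit and H in the pattern of a 1,2,4,5-tetrasubstituted anisole. C1=C10 is one of its former aromatic bonds. The seventh atom, C5, is a bare CH shared with ring A and adjacent to C4, which can be the carbonyl that stabilises a diazo carbon.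
4. Ring order: the benzene ring is bought. Ring A (C1–C2–C3–C4–C5) is the only ring that has to be closed, and it is closed last. The same event enlarges the benzene ring to ring B by bond breaking, not by a further closure.
5. The diazoketone comes from methyl 2-methoxy-4-methylbenzoate, MeMgBr and but-3-en-2-ol (iodination, Grignard addition, Heck arylation, diazo transfer).

Key step: step 6

Assumption: guaiane numbering is used for all bicyclic compounds (C1/C5 ring fusion, C4 and C10 methyl-bearing, C7 side chain with C11, C8 oxygen, C15 the carbon on C4). Which antipode of the PTTL catalyst (PTTL = N-phthaloyl-tert-leucinate) gives the (8aR) Büchner product must be found by experiment.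

Step 1
Reactants: 1 methyl 2-methoxy-4-methylbenzoate
Product: 2 methyl 5-iodo-2-methoxy-4-methylbenzoate
Conditions: NIS (1.1 equiv), CF3CO2H (1 equiv), MeCN, rt
Reagents that add atoms: N-iodosuccinimide O=C1CCC(=O)N1I
Why: Electrophilic aromatic iodination goes to C5 of the benzoate (the future C1) because this position is para to the methoxy group, ortho to the methyl group and meta to the ester, whereas the only other activated position lies between two substituents.

Step 2
Reactants: 2 methyl 5-iodo-2-methoxy-4-methylbenzoate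
Product: 3 2-(5-iodo-2-methoxy-4-methylphenyl)propan-2-ol
Conditions: MeMgBr (3 equiv), THF, 0 °C to rt
Reagents that add atoms: methylmagnesium bromide C[Mg]Br
Why: Double Grignard addition to the ester builds the tertiary carbinol C11 with both of its methyl groups, and MeMgBr is too poor an exchange reagent to touch the aryl iodide at this temperature.

Step 3
Reactants: 3 2-(5-iodo-2-methoxy-4-methylphenyl)propan-2-ol; 4 but-3-en-2-ol (racemic)
Product: 5 4-[5-(2-hydroxypropan-2-yl)-4-methoxy-2-methylphenyl]butan-2-one
Conditions: Pd(OAc)2 (3 mol %), n-Bu4NCl, NaHCO3, DMF, 60 °C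
Reagents that add atoms: none
Why: Heck arylation of an allylic alcohol under Jeffery conditions: the aryl group adds to the terminal alkene carbon, β-hydride elimination runs towards the carbinol carbon and the enol tautomerises, so the saturated methyl ketone (C2–C3–C4–C5) forms directly and the stereocentre of 4 is erased.

Step 4
Reactants: 5 4-[5-(2-hydroxypropan-2-yl)-4-methoxy-2-methylphenyl]butan-2-one
Product: 6 4-{4-methoxy-2-methyl-5-[2-(trimethylsilyloxy)propan-2-yl]phenyl}butan-2-one
Conditions: 1-(trimethylsilyl)imidazole (2 equiv), CH2Cl2, rt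
Reagents that add atoms: 1-(trimethylsilyl)imidazole C[Si](C)(C)n1ccnc1
Why: Silyl transfer from this neutral donor caps the hindered tertiary alcohol without enolising the ketone, which keeps the O–H group out of the acylation, carbene and titanium steps that follow.

Step 5
Reactants: 6 4-{4-methoxy-2-methyl-5-[2-(trimethylsilyloxy)propan-2-yl]phenyl}butan-2-one
Product: 8 1-diazo-4-{4-methoxy-2-methyl-5-[2-(trimethylsilyloxy)propan-2-yl]phenyl}butan-2-one, via trifluoroacetyl diketone 7 (not isolated)
Conditions: LiN(SiMe3)2 (1.1 equiv), THF, −78 °C; CF3CO2CH2CF3 (1.2 equiv); solvent exchange; MsN3 (1.5 equiv), Et3N, H2O (1 equiv), MeCN, rt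
Reagents that add atoms: 2,2,2-trifluoroethyl trifluoroacetate O=C(OCC(F)(F)F)C(F)(F)F; methanesulfonyl azide CS(=O)(=O)N=[N+]=[N-]
Why: Detrifluoroacetylative diazo transfer (Danheiser variant of the Regitz reaction): the kinetic enolate on the methyl side is trifluoroacetylated so that only C5 is activated, and the diketone 7 then takes up N2 from MsN3 with loss of the trifluoroacetyl group.

Step 6
Reactants: 8 1-diazo-4-{4-methoxy-2-methyl-5-[2-(trimethylsilyloxy)propan-2-yl]phenyl}butan-2-one
Product: 10 (8aR)-6-methoxy-4-methyl-7-[2-(trimethylsilyloxy)propan-2-yl]-3,8a-dihydroazulen-1(2H)-one, via norcaradiene 9 (not isolated)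
Conditions: Rh2(PTTL)4 (1 mol %, enantiomer giving the 8aR configuration of 10), CH2Cl2, slow addition of 8, 0 °C to rt; filtration through neutral alumina, used at once
Reagents that add atoms: none
Why: Loss of N2 gives a rhodium-bound carbene at C5 that adds across the C1–C6 bond of the arene (asynchronous cyclopropanation led by C1, which lies para to the methoxy group) to give norcaradiene 9, whose disrotatory 6π electrocyclic opening of the C1–C6 bond releases the cyclopropane strain and gives cycloheptatriene 10. The closest known reaction type is the catalytic asymmetric intramolecular Büchner reaction of 1-diazo-4-arylbutan-2-ones to 3,8a-dihydroazulen-1(2H)-ones. Ring A is closed by the C5–C1 bond in a [2+1] cycloaddition in which the three-atom tether C2–C3–C4 lets the carbene reach only an ipso/ortho bond, and ring B arises in the same operation by insertion of C5 between C1 and C6 of the benzene ring. The only stereocentre that survives, C5, is set by the chiral carboxylate pocket of the catalyst, which selects the arene face that meets the carbene. Regioselectivity between the two ipso/ortho bonds is needed and is secured by the methyl group on C10, which blocks the C1–C10 bond so that the unsubstituted C6–H position reacts, while the silyl ether removes O–H insertion as a competitor. In one step the flat arene thus gives both rings, the tetrasubstituted C1=C10 alkene in its final place, C8 at the ketone oxidation level (enol ether), the C6=C7 alkene for later hydride delivery and the C4 carbonyl for the last carbon.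

Step 7
Reactants: 10 (8aR)-6-methoxy-4-methyl-7-[2-(trimethylsilyloxy)propan-2-yl]-3,8a-dihydroazulen-1(2H)-one
Product: 11 (8aS)-6-methoxy-4-methyl-1-methylidene-7-[2-(trimethylsilyloxy)propan-2-yl]-1,2,3,8a-tetrahydroazulene
Conditions: Cp2TiMe2 (2.5 equiv), toluene, 65 °C, dark
Reagents that add atoms: Cp2TiMe2 [CH3-].[CH3-].[Ti+4].c1cc[cH-]c1.c1cc[cH-]c1
Why: Petasis methylenation: Cp2Ti=CH2 released thermally from Cp2TiMe2 adds to the C4 carbonyl and cycloreverts to the alkene, and because the reagent is neither a Brønsted base nor a strong Lewis acid, the labile C5–H, the enol ether and the silyl ether should survive (the descriptor at C5 changes only through CIP priorities).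

Step 8
Reactants: 11 (8aS)-6-methoxy-4-methyl-1-methylidene-7-[2-(trimethylsilyloxy)propan-2-yl]-1,2,3,8a-tetrahydroazulene
Product: 12 (3aS)-5-(2-hydroxypropan-2-yl)-8-methyl-3-methylidene-2,3,3a,7-tetrahydroazulen-6(1H)-one
Conditions: oxalic acid (0.2 equiv), THF/H2O (4:1), 0 °C
Reagents that add atoms: water O
Why: Mild acid hydrolysis of a dienol ether under kinetic control: protonation at C9 and loss of methanol leave the C1=C10 alkene out of conjugation, as in the hydrolysis of Birch-type enol ethers, and the same medium cleaves the trimethylsilyl ether.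

Step 9
Reactants: 12 (3aS)-5-(2-hydroxypropan-2-yl)-8-methyl-3-methylidene-2,3,3a,7-tetrahydroazulen-6(1H)-one
Product: 13 (3aS,5R)-5-(2-hydroxypropan-2-yl)-8-methyl-3-methylidene-2,3,3a,4,5,7-hexahydroazulen-6(1H)-one
Conditions: [(Ph3P)CuH]6 (0.4 equiv), H2O (5 equiv), degassed toluene, rt
Reagents that add atoms: none
Why: Copper hydride conjugate reduction is specific for the enone and ignores the isolated alkenes; hydride goes to C6 and C7 is then protonated by water on the convex face that carries H5, giving the epimer that is also thermodynamically preferred (side chain pseudo-equatorial), so kinetic and equilibrium control point the same way.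

Step 10
Reactants: 13 (3aS,5R)-5-(2-hydroxypropan-2-yl)-8-methyl-3-methylidene-2,3,3a,4,5,7-hexahydroazulen-6(1H)-one
Product: 14 (3aS,5S,6S)-5-(2-hydroxypropan-2-yl)-8-methyl-3-methylidene-1,2,3,3a,4,5,6,7-octahydroazulen-6-ol
Conditions: Me4NBH(OAc)3 (5 equiv), MeCN/AcOH (1:1), −25 °C
Reagents that add atoms: none
Why: Saksena–Evans reduction: the C11 hydroxyl exchanges onto boron and delivers hydride to the face of the C8 carbonyl on which the side chain sits, so the new C8–OH ends up trans to the C7 substituent, while the reagent is too weak to reduce the ketone by an undirected path.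

Step 11
Reactants: 14 (3aS,5S,6S)-5-(2-hydroxypropan-2-yl)-8-methyl-3-methylidene-1,2,3,3a,4,5,6,7-octahydroazulen-6-ol
Product: 15 (3S,3aS,5S,6S)-5-(2-hydroxypropan-2-yl)-3,8-dimethyl-1,2,3,3a,4,5,6,7-octahydroazulen-6-ol
Conditions: H2 (1 atm), RhCl(PPh3)3 (10 mol %), benzene/EtOH (1:1), rt
Reagents that add atoms: none
Why: Homogeneous hydrogenation with RhCl(PPh3)3 discriminates by substitution (the 1,1-disubstituted C4=C15 reacts, the tetrasubstituted C1=C10 does not) and should add H2 from the face of H5, opposite to the C5–C6 bond, which places the new methyl group cis to C6 as required at C4.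

Step 12
Reactants: 16 (E)-4-hydroxycinnamic acid (p-coumaric acid)
Product: 17 (E)-4-acetoxycinnamic acid
Conditions: Ac2O (1.5 equiv), pyridine, rt; then H2O
Reagents that add atoms: acetic anhydride CC(=O)OC(C)=O
Why: O-Acetylation of the phenol blocks self-condensation of the hydroxy acid in the coupling step, and any mixed anhydride is hydrolysed on aqueous work-up.

Step 13
Reactants: 15 (3S,3aS,5S,6S)-5-(2-hydroxypropan-2-yl)-3,8-dimethyl-1,2,3,3a,4,5,6,7-octahydroazulen-6-ol; 17 (E)-4-acetoxycinnamic acid
Product: 18 (3S,3aS,5S,6S)-5-(2-hydroxypropan-2-yl)-3,8-dimethyl-1,2,3,3a,4,5,6,7-octahydroazulen-6-yl (E)-3-(4-acetoxyphenyl)prop-2-enoate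
Conditions: DCC (1.3 equiv), DMAP (0.2 equiv), CH2Cl2, 0 °C to rt
Reagents that add atoms: none
Why: Steglich esterification acylates the secondary C8 hydroxyl with retention of configuration, the tertiary C11 hydroxyl being too hindered to compete.

Step 14
Reactants: 18 (3S,3aS,5S,6S)-5-(2-hydroxypropan-2-yl)-3,8-dimethyl-1,2,3,3a,4,5,6,7-octahydroazulen-6-yl (E)-3-(4-acetoxyphenyl)prop-2-enoate
Product: 19 (3S,3aS,5S,6S)-5-(2-hydroxypropan-2-yl)-3,8-dimethyl-1,2,3,3a,4,5,6,7-octahydroazulen-6-yl (E)-3-(4-hydroxyphenyl)prop-2-enoate (CNP0403230.1)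
Conditions: K2CO3 (0.2 equiv), MeOH, 0 °C
Reagents that add atoms: none
Why: Base-catalysed transesterification removes the aryl acetate, whose phenoxide leaving group makes it far more reactive than the hindered secondary cinnamate, and leaves the four stereocentres and both alkenes untouched.

**Compound list**
1 | methyl 2-methoxy-4-methylbenzoate | COC(=O)c1ccc(C)cc1OC | starting material
2 | methyl 5-iodo-2-methoxy-4-methylbenzoate | COC(=O)c1cc(I)c(C)cc1OC | intermediate
3 | 2-(5-iodo-2-methoxy-4-methylphenyl)propan-2-ol | COc1cc(C)c(I)cc1C(C)(C)O | intermediate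
4 | but-3-en-2-ol (racemic) | C=CC(C)O | starting material
5 | 4-[5-(2-hydroxypropan-2-yl)-4-methoxy-2-methylphenyl]butan-2-one | COc1cc(C)c(CCC(C)=O)cc1C(C)(C)O | intermediate
6 | 4-{4-methoxy-2-methyl-5-[2-(trimethylsilyloxy)propan-2-yl]phenyl}butan-2-one | COc1cc(C)c(CCC(C)=O)cc1C(C)(C)O[Si](C)(C)C | intermediate
7 | 1,1,1-trifluoro-6-{4-methoxy-2-methyl-5-[2-(trimethylsilyloxy)propan-2-yl]phenyl}hexane-2,4-dione (not isolated) | COc1cc(C)c(CCC(=O)CC(=O)C(F)(F)F)cc1C(C)(C)O[Si](C)(C)C | intermediate
8 | 1-diazo-4-{4-methoxy-2-methyl-5-[2-(trimethylsilyloxy)propan-2-yl]phenyl}butan-2-one | COc1cc(C)c(CCC(=O)C=[N+]=[N-])cc1C(C)(C)O[Si](C)(C)C | intermediate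
9 | norcaradiene valence tautomer of 10 (cyclopropane C1–C5–C6, H5 over the cyclohexadiene; not isolated) | CC1=CC(OC)=C(C(C)(C)O[Si](C)(C)C)[C@@H]2[C@H]3C(=O)CC[C@@]123 | intermediate
10 | (8aR)-6-methoxy-4-methyl-7-[2-(trimethylsilyloxy)propan-2-yl]-3,8a-dihydroazulen-1(2H)-one | CC1=C2CCC(=O)[C@@H]2C=C(C(C)(C)O[Si](C)(C)C)C(OC)=C1 | intermediate
11 | (8aS)-6-methoxy-4-methyl-1-methylidene-7-[2-(trimethylsilyloxy)propan-2-yl]-1,2,3,8a-tetrahydroazulene | CC1=C2CCC(=C)[C@@H]2C=C(C(C)(C)O[Si](C)(C)C)C(OC)=C1 | intermediate
12 | (3aS)-5-(2-hydroxypropan-2-yl)-8-methyl-3-methylidene-2,3,3a,7-tetrahydroazulen-6(1H)-one | CC1=C2CCC(=C)[C@@H]2C=C(C(C)(C)O)C(=O)C1 | intermediate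
13 | (3aS,5R)-5-(2-hydroxypropan-2-yl)-8-methyl-3-methylidene-2,3,3a,4,5,7-hexahydroazulen-6(1H)-one | CC1=C2CCC(=C)[C@@H]2C[C@H](C(C)(C)O)C(=O)C1 | intermediate
14 | (3aS,5S,6S)-5-(2-hydroxypropan-2-yl)-8-methyl-3-methylidene-1,2,3,3a,4,5,6,7-octahydroazulen-6-ol | CC1=C2CCC(=C)[C@@H]2C[C@H](C(C)(C)O)[C@@H](O)C1 | intermediate
15 | (3S,3aS,5S,6S)-5-(2-hydroxypropan-2-yl)-3,8-dimethyl-1,2,3,3a,4,5,6,7-octahydroazulen-6-ol | CC1=C2CC[C@H](C)[C@@H]2C[C@H](C(C)(C)O)[C@@H](O)C1 | intermediate
16 | (E)-4-hydroxycinnamic acid | O=C(O)/C=C/c1ccc(O)cc1 | starting material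
17 | (E)-4-acetoxycinnamic acid | CC(=O)Oc1ccc(/C=C/C(=O)O)cc1 | intermediate
18 | (3S,3aS,5S,6S)-5-(2-hydroxypropan-2-yl)-3,8-dimethyl-1,2,3,3a,4,5,6,7-octahydroazulen-6-yl (E)-3-(4-acetoxyphenyl)prop-2-enoate | CC1=C2CC[C@H](C)[C@@H]2C[C@H](C(C)(C)O)[C@@H](OC(=O)/C=C/c2ccc(OC(C)=O)cc2)C1 | intermediate
19 | CNP0403230.1 | CC1=C2CC[C@H](C)[C@@H]2C[C@H](C(C)(C)O)[C@@H](OC(=O)/C=C/c2ccc(O)cc2)C1 | target

**Step count**
Total step count: 14. Longest linear sequence: 13 (steps 1–11, 13, 14).

**Steps most likely to fail**

Step 6. The catalyst may discriminate poorly between the two arene faces. Part of the carbene may add to the methyl-bearing C1–C10 bond because the C7 group crowds C6. The doubly allylic C5–H next to the ketone may enolise during isolation, which would erode the only stereocentre.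
- The fallback replaces asymmetric catalysis by a resolution that is coupled to the methylenation. It sets out from 8.
- Rh2(OAc)4 in CH2Cl2 gives the racemic azulenone F1.
- Addition of lithiated (S)-N,S-dimethyl-S-phenylsulfoximine (THF, −78 °C) to the C4 ketone from the H5 face gives two diastereomeric adducts, which are separated by chromatography. The wanted one is the β-hydroxysulfoximine F2.
- Reductive elimination with Al(Hg) in buffered THF/H2O/AcOH (sulfoximine methylenation) gives the exocyclic alkene. The fallback comes back to the route at 11, so step 7 is replaced as well.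

Step 8. The C1=C10 alkene may drift into conjugation through the C8/C9 dienol. Vinylogous enolisation through C5–H may racemise the material. The tertiary allylic C11–O bond may ionise.
- The fallback never releases the enone and delivers hydrogen before the carbonyl is unmasked. It sets out from 11.
- Pyridinium p-toluenesulfonate (cat.) in MeOH/HC(OMe)3 at 0 °C adds methanol to the enol ether and removes the silyl group, giving the non-enolisable dimethyl ketal F3.
- Hydroxyl-assisted hydrogenation with [Ir(cod)(PCy3)(py)]PF6 and H2 in CH2Cl2 should saturate C6=C7 and C4=C15 from the H5 face and spare C1=C10, giving the saturated ketal F4.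
- Oxalic acid on wet silica gel gives the ketone F5.
- Directed reduction of F5 with Me4NBH(OAc)3, as in step 10, comes back to the route at 15. Steps 9 to 11 are replaced.

Step 11. Facial selectivity at C4 may be poor, or a rhodium hydride may move the exocyclic alkene into ring A before it is reduced.
- The fallback replaces hydrogenation by hydroboration and deoxygenation. It sets out from 14.
- Excess 9-BBN in THF, then NaBO3, places boron on C15 and hydrogen on C4 from the H5 face, giving the triol F6.
- TsCl in pyridine at 0 °C sulfonylates only the primary alcohol, giving the tosylate F7.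
- LiEt3BH in THF displaces the sulfonate by hydride and comes back to the route at 15.

**Further compounds**
F1 | step 6 | racemic 6-methoxy-4-methyl-7-[2-(trimethylsilyloxy)propan-2-yl]-3,8a-dihydroazulen-1(2H)-one | CC1=C2CCC(=O)C2C=C(C(C)(C)O[Si](C)(C)C)C(OC)=C1
F2 | step 6 | β-hydroxysulfoximine from F1 and (S)-N,S-dimethyl-S-phenylsulfoximine, diastereomer with the C5 configuration of 11 and the CH2S group on the H5 face | CC1=C2CC[C@@](O)(C[S@@](=O)(=NC)c3ccccc3)[C@@H]2C=C(C(C)(C)O[Si](C)(C)C)C(OC)=C1
F3 | step 8 | 2-[(3aS)-6,6-dimethoxy-8-methyl-3-methylidene-1,2,3,3a,6,7-hexahydroazulen-5-yl]propan-2-ol | CC1=C2CCC(=C)[C@@H]2C=C(C(C)(C)O)C(OC)(OC)C1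
F4 | step 8 | 2-[(3S,3aS,5R)-6,6-dimethoxy-3,8-dimethyl-1,2,3,3a,4,5,6,7-octahydroazulen-5-yl]propan-2-ol | CC1=C2CC[C@H](C)[C@@H]2C[C@H](C(C)(C)O)C(OC)(OC)C1
F5 | step 8 | (3S,3aS,5R)-5-(2-hydroxypropan-2-yl)-3,8-dimethyl-2,3,3a,4,5,7-hexahydroazulen-6(1H)-one | CC1=C2CC[C@H](C)[C@@H]2C[C@H](C(C)(C)O)C(=O)C1
F6 | step 11 | (3S,3aS,5S,6S)-3-(hydroxymethyl)-5-(2-hydroxypropan-2-yl)-8-methyl-1,2,3,3a,4,5,6,7-octahydroazulen-6-ol | CC1=C2CC[C@H](CO)[C@@H]2C[C@H](C(C)(C)O)[C@@H](O)C1
F7 | step 11 | primary 4-methylbenzenesulfonate of F6 | CC1=C2CC[C@H](COS(=O)(=O)c3ccc(C)cc3)[C@@H]2C[C@H](C(C)(C)O)[C@@H](O)C1
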